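**Plan**

1. Retrosynthesis: the C2–C1' bond between the pyranone ring and the B ring is cut first. The B-ring half goes back through its C1'–I and C3'–O bonds to 1,2,4-trimethoxybenzene, and the chromone half through its O1–C2 and C2–C3 bonds to an o-hydroxyacetophenone.
2. Forward: the pyranone ring is closed on the A ring first (5,6,7-trimethoxychromone). The B ring is hydroxylated between two methoxy groups, acetylated and iodinated. The halves are joined, then BCl3 and methanol release the 5-OH and 3'-OH.
3. Enabling feature on the chromone: C2–H is the sp2 C–H between ring oxygen O1 and the vinylogous C4 carbonyl, and the C4=O/5-OMe pocket binds MgCl2. A hindered zinc amide should therefore metalate C2 directly, so no 2-halochromone is needed.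
4. Enabling feature on the B ring: C1' is para to the 4'-methoxy and ortho to the 2'-methoxy group. The acetyl group on O3' and the methyl group on O5 are helpers removed in the last step; the acetate also weakens the only competing director, the oxygen para to C6'.
5. Stereochemistry: the target has no stereocentre, no stereogenic double bond and no hindered biaryl axis, so nothing has to be set.

Key step: step 5

Assumption: compounds 1 and 4 are taken as catalogue chemicals; because the target is achiral, the request for a single enantiomer asks for nothing beyond the constitution.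

**Route**

Step 1
Reactants: 1 1-(6-hydroxy-2,3,4-trimethoxyphenyl)ethan-1-one
Product: 3 5,6,7-trimethoxy-4H-chromen-4-one, via enaminone 2 (not isolated)
Conditions: DMF-DMA (3 equiv), toluene, 100 °C; then conc. HCl, CH2Cl2, 40 °C
Reagents that add atoms: N,N-dimethylformamide dimethyl acetal, COC(OC)N(C)C
Why: Enaminone annulation: the acetyl methyl group condenses with the amide acetal to the (E)-enaminone 2, and under acid the ortho phenol adds to the amine-bearing carbon with loss of dimethylamine (6-endo addition–elimination), which should give the 2,3-unsubstituted chromone without creating a stereocentre.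

Step 2
Reactants: 4 1,2,4-trimethoxybenzene
Product: 7 2,3,6-trimethoxyphenol, via aryllithium 5 (not isolated), via arylboronate 6 (not isolated)
Conditions: n-BuLi, THF, 0 °C → rt; B(OMe)3, −78 °C → rt; then AcOH, 30% H2O2, 0 °C → rt
Reagents that add atoms: hydrogen peroxide, OO
Why: Directed ortho-lithiation followed by borylation and peroxide oxidation: C3–H of 4 is the only C–H flanked by two methoxy groups, so n-BuLi should remove it selectively, the aryllithium is trapped on boron, and the 1,2-aryl shift from boron to oxygen places the hydroxyl group at that carbon.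

Step 3
Reactants: 7 2,3,6-trimethoxyphenol
Product: 8 2,3,6-trimethoxyphenyl acetate
Conditions: Ac2O, pyridine, DMAP (cat.), CH2Cl2, rt
Reagents that add atoms: acetic anhydride, CC(=O)OC(C)=O
Why: DMAP-catalysed O-acetylation of a 2,6-disubstituted phenol, which masks the phenol and turns its oxygen from the strongest into the weakest donor of the ring before the halogenation.

Step 4
Reactants: 8 2,3,6-trimethoxyphenyl acetate
Product: 9 3-iodo-2,5,6-trimethoxyphenyl acetate
Conditions: NIS (1.05 equiv), TFA (0.2 equiv), MeCN, 0 °C → rt, dark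
Reagents that add atoms: N-iodosuccinimide, O=C1CCC(=O)N1I
Why: Electrophilic aromatic iodination with acid-activated NIS: of the two free C–H positions, C3 is ortho to one methoxy group and para to another, whereas C4 is para only to the acetoxy oxygen, whose lone pair is tied up in the ester and twisted out of conjugation by its two neighbours, so iodine should enter at C3.

Step 5
Reactants: 3 5,6,7-trimethoxy-4H-chromen-4-one; 9 3-iodo-2,5,6-trimethoxyphenyl acetate
Product: 11 2,3,6-trimethoxy-5-(5,6,7-trimethoxy-4-oxo-4H-chromen-2-yl)phenyl acetate, via diorganozinc 10 (not isolated)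
Conditions: 3 (1.3 equiv), TMP2Zn·2MgCl2·2LiCl (0.55 equiv per 3), THF, −30 °C; then 9 (1.0 equiv), Pd(dba)2 (3 mol %), SPhos (6 mol %), 25 → 50 °C
Reagents that add atoms: none
Why: The MgCl2 carried by the base binds the C4 carbonyl/5-OMe pocket, and the TMP–zinc amide then removes C2–H, the sp2 proton between O1 and the Lewis-acid-activated vinylogous carbonyl, to give the bis(chromen-2-yl)zinc 10; Pd(0) inserts into the C–I bond of 9, the chromenyl group passes from zinc to palladium, and reductive elimination forms the C2–C1' bond. The closest known reaction type is the Lewis-acid-triggered C2 zincation of chromones with TMP–zinc bases followed by Negishi cross-coupling with aryl iodides to give flavones. No ring is closed and no stereocentre is formed; the new aryl–heteroaryl axis has a single ortho substituent on the B-ring side and should rotate freely. The step needs metalation at C2 and not at C3 or C8, which the magnesium salt is there to secure, because complexation of the carbonyl raises the acidity of C2–H and keeps the amide from being delivered by the carbonyl oxygen to C3, while the arene C8–H is not acidic enough for a zinc amide at −30 °C. It also needs chemoselective reaction at the C–I bond, which is secured because the aryl acetate and the methyl ethers are inert to the organozinc and to Pd(0); the position on the B ring is fixed by the iodide.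

Step 6
Reactants: 11 2,3,6-trimethoxy-5-(5,6,7-trimethoxy-4-oxo-4H-chromen-2-yl)phenyl acetate
Product: 13 5-hydroxy-2-(3-hydroxy-2,4,5-trimethoxyphenyl)-6,7-dimethoxy-4H-chromen-4-one (psiadiarabicin), via 5-hydroxyflavone acetate 12 (not isolated)
Conditions: BCl3 (3 equiv), CH2Cl2, −78 → 0 °C; then MeOH, 0 → 40 °C
Reagents that add atoms: none
Why: Chelation-controlled Lewis-acid demethylation: BCl3 bound to the C4 carbonyl should cleave only the peri 5-methoxy group through a six-membered chelate, and the HCl formed on the methanol quench should remove the aryl acetate by acid-catalysed transesterification, leaving the five other methyl ethers in place.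

**Compound list**

1 | 1-(6-hydroxy-2,3,4-trimethoxyphenyl)ethan-1-one | CC(=O)c1c(O)cc(OC)c(OC)c1OC | starting material
2 | (E)-3-(dimethylamino)-1-(6-hydroxy-2,3,4-trimethoxyphenyl)prop-2-en-1-one | CN(C)/C=C/C(=O)c1c(O)cc(OC)c(OC)c1OC | intermediate
3 | 5,6,7-trimethoxy-4H-chromen-4-one | COc1cc2occc(=O)c2c(OC)c1OC | intermediate
4 | 1,2,4-trimethoxybenzene | COc1ccc(OC)c(OC)c1 | starting material
5 | (2,3,6-trimethoxyphenyl)lithium | [Li]c1c(OC)ccc(OC)c1OC | intermediate
6 | dimethyl (2,3,6-trimethoxyphenyl)boronate | COB(OC)c1c(OC)ccc(OC)c1OC | intermediate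
7 | 2,3,6-trimethoxyphenol | COc1ccc(OC)c(O)c1OC | intermediate
8 | 2,3,6-trimethoxyphenyl acetate | CC(=O)Oc1c(OC)ccc(OC)c1OC | intermediate
9 | 3-iodo-2,5,6-trimethoxyphenyl acetate | CC(=O)Oc1c(OC)c(I)cc(OC)c1OC | intermediate
10 | bis(5,6,7-trimethoxy-4-oxo-4H-chromen-2-yl)zinc (MgCl2/LiCl complex) | COc1cc2oc([Zn]c3cc(=O)c4c(OC)c(OC)c(OC)cc4o3)cc(=O)c2c(OC)c1OC | intermediate
11 | 2,3,6-trimethoxy-5-(5,6,7-trimethoxy-4-oxo-4H-chromen-2-yl)phenyl acetate | COc1cc(-c2cc(=O)c3c(OC)c(OC)c(OC)cc3o2)c(OC)c(OC(C)=O)c1OC | intermediate
12 | 5-(5-hydroxy-6,7-dimethoxy-4-oxo-4H-chromen-2-yl)-2,3,6-trimethoxyphenyl acetate | COc1cc(-c2cc(=O)c3c(O)c(OC)c(OC)cc3o2)c(OC)c(OC(C)=O)c1OC | intermediate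
13 | 5-hydroxy-2-(3-hydroxy-2,4,5-trimethoxyphenyl)-6,7-dimethoxy-4H-chromen-4-one (psiadiarabicin) | COc1cc(-c2cc(=O)c3c(O)c(OC)c(OC)cc3o2)c(OC)c(O)c1OC | target

**Step count**

Total steps: 6. Longest linear sequence: 5 steps (steps 2, 3, 4, 5, 6, from 4 to 13).

**Steps most likely to fail**

Risk 1 (step 5). The zinc amide may metalate C3 in place of C2, a C3-metalated pyranone may open to the phenoxide ynone, and transmetalation to the ortho-methoxy arylpalladium may be slow enough for homocoupling and protodezincation to take over. The fallback reverses the polarity of the union and sets out from iodide 9 and chromone 3. Miyaura borylation of 9 (B2pin2, Pd(dppf)Cl2, KOAc, dioxane, 85 °C) should give 2,3,6-trimethoxy-5-(4,4,5,5-tetramethyl-1,3,2-dioxaborolan-2-yl)phenyl acetate F1. F1 and 3 are then joined by a Pd(II)-catalysed oxidative boron-Heck arylation (Pd(TFA)2, 5-nitro-1,10-phenanthroline, O2, DMSO, 100 °C). In this manifold the aryl–palladium species adds 1,4 to the enone, so the aryl group can arrive only at C2, and β-hydride elimination returns the flavone. The route is rejoined at 11.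

Risk 2 (step 4). The electrophile may attack C4 of 8 (para to the acetoxy group) to a significant extent, or iodinate twice, and the isomers may be hard to separate. The fallback fixes the position by ipso-substitution instead of by the balance of directing groups, and sets out from 4. NBS in MeCN should brominate 4 at C5 to 1-bromo-2,4,5-trimethoxybenzene F2. Bromine–lithium exchange (n-BuLi, THF, −78 °C) gives (2,4,5-trimethoxyphenyl)lithium F3, which TMSCl traps as trimethyl(2,4,5-trimethoxyphenyl)silane F4. Lithiation of F4 between the two methoxy groups (n-BuLi, TMEDA, THF, 0 °C; the silyl group shields its own ortho C–H) gives [2,3,6-trimethoxy-5-(trimethylsilyl)phenyl]lithium F5. B(OMe)3 converts it into dimethyl [2,3,6-trimethoxy-5-(trimethylsilyl)phenyl]boronate F6, and H2O2/AcOH into 2,3,6-trimethoxy-5-(trimethylsilyl)phenol F7. Acetylation as in step 3 gives 2,3,6-trimethoxy-5-(trimethylsilyl)phenyl acetate F8, and ICl (CH2Cl2, −78 → 0 °C) replaces silicon by iodine at the same carbon. The route is rejoined at 9.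

Risk 3 (step 6). Once the 5-O–boron chelate has formed, BCl3 may go on to cleave the neighbouring 6-methoxy group or a methoxy group next to the acetoxy group on the B ring, and the acid methanolysis of the hindered acetate may stall. The fallback moves the demethylation to the chromone, where no B ring is present, and ends with a mild acetal cleavage; it sets out from 3. BCl3 (CH2Cl2, 0 °C) should convert 3 into 5-hydroxy-6,7-dimethoxy-4H-chromen-4-one F9, and NaH/MOMCl (DMF, 0 °C) into 6,7-dimethoxy-5-(methoxymethoxy)-4H-chromen-4-one F10. Zincation as in step 5 gives bis[6,7-dimethoxy-5-(methoxymethoxy)-4-oxo-4H-chromen-2-yl]zinc F11, and Negishi coupling with 9 gives 5-[6,7-dimethoxy-5-(methoxymethoxy)-4-oxo-4H-chromen-2-yl]-2,3,6-trimethoxyphenyl acetate F12. HCl in MeOH (from AcCl, 0 °C → rt) then removes the methoxymethyl and acetyl groups together, and the route is rejoined at the target 13.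

**Further compounds**

F1 | step 5 | 2,3,6-trimethoxy-5-(4,4,5,5-tetramethyl-1,3,2-dioxaborolan-2-yl)phenyl acetate | CC(=O)Oc1c(OC)c(B2OC(C)(C)C(C)(C)O2)cc(OC)c1OC
F2 | step 4 | 1-bromo-2,4,5-trimethoxybenzene | COc1cc(OC)c(Br)cc1OC
F3 | step 4 | (2,4,5-trimethoxyphenyl)lithium | [Li]c1cc(OC)c(OC)cc1OC
F4 | step 4 | trimethyl(2,4,5-trimethoxyphenyl)silane | COc1cc(OC)c([Si](C)(C)C)cc1OC
F5 | step 4 | [2,3,6-trimethoxy-5-(trimethylsilyl)phenyl]lithium | [Li]c1c(OC)c([Si](C)(C)C)cc(OC)c1OC
F6 | step 4 | dimethyl [2,3,6-trimethoxy-5-(trimethylsilyl)phenyl]boronate | COB(OC)c1c(OC)c([Si](C)(C)C)cc(OC)c1OC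
F7 | step 4 | 2,3,6-trimethoxy-5-(trimethylsilyl)phenol | COc1cc([Si](C)(C)C)c(OC)c(O)c1OC
F8 | step 4 | 2,3,6-trimethoxy-5-(trimethylsilyl)phenyl acetate | COc1cc([Si](C)(C)C)c(OC)c(OC(C)=O)c1OC
F9 | step 6 | 5-hydroxy-6,7-dimethoxy-4H-chromen-4-one | COc1cc2occc(=O)c2c(O)c1OC
F10 | step 6 | 6,7-dimethoxy-5-(methoxymethoxy)-4H-chromen-4-one | COCOc1c(OC)c(OC)cc2occc(=O)c12
F11 | step 6 | bis[6,7-dimethoxy-5-(methoxymethoxy)-4-oxo-4H-chromen-2-yl]zinc | COCOc1c(OC)c(OC)cc2oc([Zn]c3cc(=O)c4c(OCOC)c(OC)c(OC)cc4o3)cc(=O)c12
F12 | step 6 | 5-[6,7-dimethoxy-5-(methoxymethoxy)-4-oxo-4H-chromen-2-yl]-2,3,6-trimethoxyphenyl acetate | COCOc1c(OC)c(OC)cc2oc(-c3cc(OC)c(OC)c(OC(C)=O)c3OC)cc(=O)c12
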